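**Retrosynthetic overview**
- The pyranone ring is formed last: O1–C2 and C2–C3 come from an amide-acetal annulation of an o-hydroxy-deoxybenzoin, and the two MOM ethers are removed in the same flask.
- The aryl–C(=O) bond comes from ortho-lithiation and Weinreb acylation of a phenol whose two ortho positions are equivalent; the single free OH then has to become O1, which forces the 6- (not 8-) substitution pattern.
- Key disconnection: the aryl–CH2 bond, made by metalating C2v-symmetric 3,5-bis(MOM)phenol on its symmetry axis and opening (S)-2-isopropenyloxirane, which carries the stereocentre.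
- The symmetric phenol comes from phloroglucinol; the epoxide comes from methacrolein by Corey–Chaykovsky epoxidation and hydrolytic kinetic resolution.
- Ring order: A ring (phloroglucinol) and B ring (anisyl unit) are bought; the C ring is closed at the end.

Assumption: the stereocentre in the target SMILES is (R); phloroglucinol, methacrolein, (4-methoxyphenyl)acetyl chloride and the (S,S)-(salen)Co precatalyst are purchased.

**Route**

Step 1
Reactants: 1 phloroglucinol (benzene-1,3,5-triol)
Product: 2 3,5-bis(methoxymethoxy)phenol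
Conditions: NaH (2.0 equiv), MOMCl (2.0 equiv), DMF, 0 °C → rt; chromatography, mono- and tris-ethers recycled
Reagents that add atoms: chloromethyl methyl ether (MOMCl), COCCl
Why: Statistical Williamson etherification (MOM protection) caps two of the three equivalent OH groups of 1, which breaks its threefold symmetry and leaves a C2v-symmetric phenol whose one free OH is destined to become O1 of the chromone (expect about 40 % of 2).

Step 2
Reactants: 3 methacrolein (2-methylprop-2-enal)
Product: 4 rac-2-(prop-1-en-2-yl)oxirane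
Conditions: Me3S+ I− (1.1 equiv), NaH (1.1 equiv), DMSO–THF, 0 °C → rt; fractional distillation
Reagents that add atoms: trimethylsulfonium iodide, C[S+](C)C.[I-]
Why: Corey–Chaykovsky epoxidation, in which the sulfonium ylide adds 1,2 to the enal and closes the oxirane with loss of dimethyl sulfide; the product is racemic at this stage.

Step 3
Reactants: 4 rac-2-(prop-1-en-2-yl)oxirane
Product: 5 (2S)-2-(prop-1-en-2-yl)oxirane
Conditions: (S,S)-(salen)Co(III)OAc (0.5 mol %), H2O (0.55 equiv), neat, 0 °C → rt, 16 h; vacuum transfer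
Reagents that add atoms: none
Why: Jacobsen hydrolytic kinetic resolution, in which the (S,S)-catalyst (by analogy with alkyl oxiranes) hydrolyses the (R)-epoxide to the diol and leaves the (S)-epoxide in high ee; this is where the only stereocentre of the target is set.

Step 4
Reactants: 2 3,5-bis(methoxymethoxy)phenol; 5 (2S)-2-(prop-1-en-2-yl)oxirane
Product: 7 4-[(2R)-2-hydroxy-3-methylbut-3-en-1-yl]-3,5-bis(methoxymethoxy)phenol, via C4-lithiated lithium phenolate 6 (not isolated)
Conditions: n-BuLi (2.2 equiv), TMEDA (2.2 equiv), THF, 0 °C → rt, 2 h; then 5 (1.3 equiv), 0 °C → rt, 12 h; aq NH4Cl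
Reagents that add atoms: none
Why: Directed ortho-metalation followed by SN2 epoxide opening: the phenoxide O–Li is a poor director, so the second n-BuLi removes the C4–H flanked by the two chelating OMOM groups, and the copper-free aryllithium attacks the unhindered CH2 of 5 without a Lewis acid (which would favour allylic or SN2′ opening); the C–O bond at the stereocentre is not touched, so the centre of 5 is carried over unchanged and is named (R) in 7 only because the CIP priorities change.

Step 5
Reactants: 8 (4-methoxyphenyl)acetyl chloride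
Product: 9 N-methoxy-2-(4-methoxyphenyl)-N-methylacetamide
Conditions: MeNH(OMe)·HCl (1.1 equiv), Et3N (2.2 equiv), CH2Cl2, 0 °C → rt
Reagents that add atoms: N,O-dimethylhydroxylamine hydrochloride, CNOC.Cl
Why: Simple N-acylation of the hydroxylamine by the acid chloride gives the Weinreb amide needed for a clean ketone synthesis.

Step 6
Reactants: 7 4-[(2R)-2-hydroxy-3-methylbut-3-en-1-yl]-3,5-bis(methoxymethoxy)phenol; 9 N-methoxy-2-(4-methoxyphenyl)-N-methylacetamide
Product: 11 1-{2-hydroxy-5-[(2R)-2-hydroxy-3-methylbut-3-en-1-yl]-4,6-bis(methoxymethoxy)phenyl}-2-(4-methoxyphenyl)ethan-1-one, via trilithiated aryl species 10 (not isolated)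
Conditions: s-BuLi (3.3 equiv), TMEDA, THF, −78 → −30 °C, 2 h; then 9 (1.2 equiv), −78 → 0 °C; aq NH4Cl
Reagents that add atoms: none
Why: Directed ortho-metalation and Weinreb ketone synthesis: once both OH groups are deprotonated, the only ring C–H bonds left are the two equivalent ones between O–Li and OMOM, so only one regioisomer can form, the chelated adduct of 9 stops at the ketone, and the carbonyl ends up next to the one free phenol; the stereocentre is not involved.

Step 7
Reactants: 11 1-{2-hydroxy-5-[(2R)-2-hydroxy-3-methylbut-3-en-1-yl]-4,6-bis(methoxymethoxy)phenyl}-2-(4-methoxyphenyl)ethan-1-one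
Product: 14 5,7-dihydroxy-6-[(2R)-2-hydroxy-3-methylbut-3-en-1-yl]-3-(4-methoxyphenyl)-4H-chromen-4-one, via enaminone 12 (not isolated), via bis-MOM isoflavone 13 (not isolated)
Conditions: Me2NCH(OMe)2 (3 equiv), toluene, 90 °C, 3 h; evaporate; then 2 M HCl in MeOH, 40 °C
Reagents that add atoms: N,N-dimethylformamide dimethyl acetal, COC(OC)N(C)C
Why: Enaminone annulation then acetal exchange: DMF-DMA condenses at the activated benzylic CH2, the only free phenol adds to the enaminone and expels dimethylamine (addition–elimination) to close the pyranone, and methanolic HCl transfers both MOM groups to methanol under conditions mild enough to leave the secondary allylic alcohol and its stereocentre intact.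

**Compound list**
1 | phloroglucinol (benzene-1,3,5-triol) | Oc1cc(O)cc(O)c1 | starting material
2 | 3,5-bis(methoxymethoxy)phenol | COCOc1cc(O)cc(OCOC)c1 | intermediate
3 | methacrolein (2-methylprop-2-enal) | CC(=C)C=O | starting material
4 | rac-2-(prop-1-en-2-yl)oxirane | C=C(C)C1CO1 | intermediate
5 | (2S)-2-(prop-1-en-2-yl)oxirane | C=C(C)[C@H]1CO1 | intermediate
6 | lithium 4-lithio-3,5-bis(methoxymethoxy)phenolate | [Li]Oc1cc(OCOC)c([Li])c(OCOC)c1 | intermediate
7 | 4-[(2R)-2-hydroxy-3-methylbut-3-en-1-yl]-3,5-bis(methoxymethoxy)phenol | C=C(C)[C@H](O)Cc1c(OCOC)cc(O)cc1OCOC | intermediate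
8 | (4-methoxyphenyl)acetyl chloride | COc1ccc(CC(Cl)=O)cc1 | starting material
9 | N-methoxy-2-(4-methoxyphenyl)-N-methylacetamide | COc1ccc(CC(=O)N(C)OC)cc1 | intermediate
10 | lithium 2-lithio-4-[(2R)-2-(lithiooxy)-3-methylbut-3-en-1-yl]-3,5-bis(methoxymethoxy)phenolate | C=C(C)[C@H](O[Li])Cc1c(OCOC)cc(O[Li])c([Li])c1OCOC | intermediate
11 | 1-{2-hydroxy-5-[(2R)-2-hydroxy-3-methylbut-3-en-1-yl]-4,6-bis(methoxymethoxy)phenyl}-2-(4-methoxyphenyl)ethan-1-one | C=C(C)[C@H](O)Cc1c(OCOC)cc(O)c(C(=O)Cc2ccc(OC)cc2)c1OCOC | intermediate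
12 | 3-(dimethylamino)-1-{2-hydroxy-5-[(2R)-2-hydroxy-3-methylbut-3-en-1-yl]-4,6-bis(methoxymethoxy)phenyl}-2-(4-methoxyphenyl)prop-2-en-1-one | C=C(C)[C@H](O)Cc1c(OCOC)cc(O)c(C(=O)C(=CN(C)C)c2ccc(OC)cc2)c1OCOC | intermediate
13 | 6-[(2R)-2-hydroxy-3-methylbut-3-en-1-yl]-3-(4-methoxyphenyl)-5,7-bis(methoxymethoxy)-4H-chromen-4-one | C=C(C)[C@H](O)Cc1c(OCOC)cc2occ(-c3ccc(OC)cc3)c(=O)c2c1OCOC | intermediate
14 | 5,7-dihydroxy-6-[(2R)-2-hydroxy-3-methylbut-3-en-1-yl]-3-(4-methoxyphenyl)-4H-chromen-4-one | C=C(C)[C@H](O)Cc1c(O)cc2occ(-c3ccc(OC)cc3)c(=O)c2c1O | target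

**Step count and risks**

Total step count: 7. Longest linear sequence: 5 steps (3 → 4 → 5 → 7 → 11 → 14); from phloroglucinol it is 4 steps.

The three steps most likely to fail:

Step 4. The second lithiation could go ortho to the phenoxide instead of between the MOM ethers, and the aryllithium could open the vinyl epoxide at the allylic carbon or in an SN2′ sense. The fallback sets out from 2 and comes back at 7. Silylate 2 (TIPSCl, imidazole) to [3,5-bis(methoxymethoxy)phenoxy]tri(propan-2-yl)silane F1. Lithiate it between the two MOM ethers (n-BuLi, THF, 0 °C; the bulky, non-coordinating OTIPS leaves no other site) and alkylate with prenyl bromide (CuBr·SMe2 cat.) to [3,5-bis(methoxymethoxy)-4-(3-methylbut-2-en-1-yl)phenoxy]tri(propan-2-yl)silane F2. Epoxidise with Shi's D-fructose-derived ketone and Oxone to (4-{[(2R)-3,3-dimethyloxiran-2-yl]methyl}-3,5-bis(methoxymethoxy)phenoxy)tri(propan-2-yl)silane F3 (use the enantiomeric ketone if the sense proves opposite). Isomerise the epoxide with Et2Al-TMP (Yamamoto) to the allylic alcohol (2R)-1-{2,6-bis(methoxymethoxy)-4-[tri(propan-2-yl)silyloxy]phenyl}-3-methylbut-3-en-2-ol F4, and cleave the silyl ether with TBAF to give 7. The stereocentre is then set by the epoxidation catalyst instead of being bought in with the epoxide.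

Step 6. Ring metalation of the polyanion may be incomplete, and the aryllithium may enolise 9 instead of adding to it. The fallback sets out from 7 and comes back at 11. Iodinate 7 with NIS (1.0 equiv, MeCN, −20 °C) at one of the two equivalent positions ortho to the phenol to give 4-[(2R)-2-hydroxy-3-methylbut-3-en-1-yl]-2-iodo-3,5-bis(methoxymethoxy)phenol F5. Deprotonate both OH groups with MeMgCl, carry out iodine–magnesium exchange with i-PrMgCl·LiCl, and add 9. The aryl Grignard reagent is far less basic than the aryllithium, so 11 forms without enolisation of the amide.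

Step 7. In the acid stage the allylic alcohol may ionise, or a freed phenol may add to the protonated alkene. The fallback sets out from 13 and comes back at 14. Stop step 7 after the DMF-DMA stage and isolate 13. Acetylate the allylic alcohol (Ac2O, pyridine, DMAP) to (2R)-1-[3-(4-methoxyphenyl)-5,7-bis(methoxymethoxy)-4-oxo-4H-chromen-6-yl]-3-methylbut-3-en-2-yl acetate F6. Remove the MOM ethers with HCl in MeOH (0 °C → rt) to give (2R)-1-[5,7-dihydroxy-3-(4-methoxyphenyl)-4-oxo-4H-chromen-6-yl]-3-methylbut-3-en-2-yl acetate F7; the acyloxy group disfavours both ionisation at the carbinol carbon and protonation of the neighbouring alkene. Finally cleave the acetate with K2CO3 in MeOH to give 14.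

**Further compounds**
F1 | step 4 | [3,5-bis(methoxymethoxy)phenoxy]tri(propan-2-yl)silane | COCOc1cc(O[Si](C(C)C)(C(C)C)C(C)C)cc(OCOC)c1
F2 | step 4 | [3,5-bis(methoxymethoxy)-4-(3-methylbut-2-en-1-yl)phenoxy]tri(propan-2-yl)silane | CC(C)=CCc1c(OCOC)cc(O[Si](C(C)C)(C(C)C)C(C)C)cc1OCOC
F3 | step 4 | (4-{[(2R)-3,3-dimethyloxiran-2-yl]methyl}-3,5-bis(methoxymethoxy)phenoxy)tri(propan-2-yl)silane | CC1(C)O[C@@H]1Cc1c(OCOC)cc(O[Si](C(C)C)(C(C)C)C(C)C)cc1OCOC
F4 | step 4 | (2R)-1-{2,6-bis(methoxymethoxy)-4-[tri(propan-2-yl)silyloxy]phenyl}-3-methylbut-3-en-2-ol | C=C(C)[C@H](O)Cc1c(OCOC)cc(O[Si](C(C)C)(C(C)C)C(C)C)cc1OCOC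
F5 | step 6 | 4-[(2R)-2-hydroxy-3-methylbut-3-en-1-yl]-2-iodo-3,5-bis(methoxymethoxy)phenol | C=C(C)[C@H](O)Cc1c(OCOC)cc(O)c(I)c1OCOC
F6 | step 7 | (2R)-1-[3-(4-methoxyphenyl)-5,7-bis(methoxymethoxy)-4-oxo-4H-chromen-6-yl]-3-methylbut-3-en-2-yl acetate | C=C(C)[C@H](OC(C)=O)Cc1c(OCOC)cc2occ(-c3ccc(OC)cc3)c(=O)c2c1OCOC
F7 | step 7 | (2R)-1-[5,7-dihydroxy-3-(4-methoxyphenyl)-4-oxo-4H-chromen-6-yl]-3-methylbut-3-en-2-yl acetate | C=C(C)[C@H](OC(C)=O)Cc1c(O)cc2occ(-c3ccc(OC)cc3)c(=O)c2c1O
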